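**Retrosynthetic overview**

1. The target is epicatechin-(4β→6)-epiafzelechin-(4β→8)-epicatechin-(4β→6)-epicatechin (units 1–4 from the top). The three interflavan C4–aryl bonds are cut as Friedel–Crafts couplings in the order 1+2, then +3, then +4; C8 bromine caps on units 1, 2 and 4 force the two 4→6 bonds.
2. Each flavan unit is cut across ring C at C3–C4 and O1–C8a. This is a formal [3+3] union of a 2-fluoro-4,6-bis(benzyloxy)benzyl chloride (C4 electrophile, C8a–F) with the O,C-dianion of an aryl(1,3-dithian-2-yl)methanol (O1 nucleophile, C3 as acyl-anion equivalent).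
3. Enabling feature: in ring A, C8a (the O1 carbon) is meta to both phenol oxygens (C5, C7) and ortho to C4a, which carries C4, so an aryl fluoride at C8a is SNAr-competent and is the only leaving group. C3 is a carbinol carbon next to the benzylic, O1-bearing C2–H, so at the ketone level (dithiane) C3 becomes a carbanion, its oxygen is silenced, and C2 becomes epimerizable.
4. The racemic flavan-3-ones are then funnelled by dynamic kinetic asymmetric hydrogenation into the 2R,3R cis alcohols; two annulations supply all four units.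
5. Ring order: ring A (from 1,3,5-trifluorobenzene) → ring C (key step, ring B arrives with the carbinol) → capping and C4 activation → oligomer assembly → global hydrogenolysis.

Key step: step 6

Remark: units are numbered 1–4 from the upper chain end; all are 2R,3R (2,3-cis) and every interflavan bond is 4β (3,4-trans). The sense of induction of the hydrogenation catalyst in steps 8 and 12 is assigned by analogy with 2-arylcycloalkanones, and the mirror-image catalyst is to be used if the first run shows the opposite sense.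

**Route**

Step 1
Reactants: 1 1,3,5-trifluorobenzene; 2 benzyl alcohol
Product: 3 1,3-bis(benzyloxy)-5-fluorobenzene
Conditions: NaH (2.1 equiv), 2 (2.1 equiv), NMP, 0 → 80 °C
Reagents that add atoms: none
Why: Double SNAr by benzyloxide should stop after two exchanges because each alkoxy group lowers the electrophilicity of the ring, leaving the fluorine that later serves as leaving group at C8a.

Step 2
Reactants: 3 1,3-bis(benzyloxy)-5-fluorobenzene
Product: 4 2,4-bis(benzyloxy)-6-fluorobenzaldehyde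
Conditions: POCl3, DMF, 0 → 60 °C; then H2O
Reagents that add atoms: N,N-dimethylformamide CN(C)C=O; water O
Why: Vilsmeier–Haack formylation should go para to one benzyloxy group and ortho to the small fluorine rather than between the two benzyloxy groups, and the minor 4-fluoro isomer is to be removed by crystallization.

Step 3
Reactants: 4 2,4-bis(benzyloxy)-6-fluorobenzaldehyde
Product: 5 [2,4-bis(benzyloxy)-6-fluorophenyl]methanol
Conditions: NaBH4, THF/MeOH, 0 °C
Reagents that add atoms: none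
Why: Borohydride reduction of an aryl aldehyde is routine and touches neither the aryl fluoride nor the benzyl ethers.

Step 4
Reactants: 5 [2,4-bis(benzyloxy)-6-fluorophenyl]methanol
Product: 6 1,5-bis(benzyloxy)-2-(chloromethyl)-3-fluorobenzene
Conditions: MsCl, Et3N, CH2Cl2, 0 °C; used crude at once
Reagents that add atoms: methanesulfonyl chloride CS(=O)(=O)Cl
Why: The mesylate of this electron-rich benzylic alcohol is displaced in situ by chloride (nucleophilic substitution at a 2,4-dialkoxybenzyl centre), and the labile chloride is not chromatographed.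

Step 5
Reactants: 7 1,3-dithiane; 8 3,4-bis(benzyloxy)benzaldehyde
Product: 9 [3,4-bis(benzyloxy)phenyl](1,3-dithian-2-yl)methanol (racemic)
Conditions: n-BuLi, THF, −30 °C; then 8, −78 °C; then H2O
Reagents that add atoms: none
Why: Corey–Seebach umpolung, 2-lithio-1,3-dithiane adding to the aryl aldehyde; the carbinol centre (future C2) is left racemic because it is equilibrated in step 8.

Step 6
Reactants: 9 [3,4-bis(benzyloxy)phenyl](1,3-dithian-2-yl)methanol; 6 1,5-bis(benzyloxy)-2-(chloromethyl)-3-fluorobenzene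
Product: 11 5,7-bis(benzyloxy)-2-[3,4-bis(benzyloxy)phenyl]spiro[chromane-3,2'-[1,3]dithiane] (racemic at C2), via lithium alkoxide of the C-benzylated carbinol 10 (not isolated)
Conditions: n-BuLi (2.0 equiv), THF, −30 °C; then 6, −78 → 0 °C; then DMPU, 65 °C
Reagents that add atoms: none
Why: n-BuLi removes first the hydroxyl proton and then the dithiane C–H of 9, and the soft carbanion (future C3, an acyl-anion equivalent) displaces chloride from the benzylic carbon of 6 (future C4) in a Corey–Seebach alkylation to give alkoxide 10; on warming in THF/DMPU the alkoxide oxygen (O1) attacks the fluorine-bearing carbon (C8a) and fluoride leaves, an intramolecular SNAr, so the step is a formal [3+3] annulation of a 1,3-dielectrophile with an O,C-dianion. The closest known reaction types are the alkylation of β-oxido 2-lithio-1,3-dithianes with benzylic halides and the closure of chromans from γ-(2-fluoroaryl) alkoxides. Ring C closes in the 6-exo mode by ipso attack on the arene through a Meisenheimer-type transition state. No stereocenter is controlled here on purpose: C3 is a spiro dithioketal carbon and C2 is carried as a racemate that step 8 funnels into one configuration. The step needs C- over O-alkylation, which the far more nucleophilic carbanion secures, and it needs O1 to be the only oxygen able to reach C8a, which the dithiane secures by holding the C3 oxygen back at the ketone level so that no five-membered dihydrobenzofuran or benzofuran can form. Fluorine is the only leaving group on ring A and lies ortho to the benzylic arm, and both benzyloxy groups are meta to it, so they do not oppose the negative charge that builds up on C8, C6 and C4a.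

Step 7
Reactants: 11 the spiro-dithiane flavan
Product: 12 5,7-bis(benzyloxy)-2-[3,4-bis(benzyloxy)phenyl]chroman-3-one (racemic, C2 labile)
Conditions: MeI, CaCO3, MeCN/H2O 9:1, 45 °C
Reagents that add atoms: water O
Why: Dithioketal hydrolysis by S-methylation and attack of water is non-oxidative and should spare the electron-rich arenes; C2 needs no protection from epimerization.

Step 8
Reactants: 12 the flavan-3-one
Product: 13 (2R,3R)-5,7-bis(benzyloxy)-2-[3,4-bis(benzyloxy)phenyl]chroman-3-ol (5,7,3',4'-tetra-O-benzyl-(−)-epicatechin)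
Conditions: RuCl2[(R)-Xyl-SDP][(S,S)-DPEN] (0.5 mol %), t-BuOK (20 mol %), H2 (50 atm), i-PrOH/toluene, 25 °C
Reagents that add atoms: none
Why: Noyori-type asymmetric hydrogenation under dynamic kinetic resolution: the base should epimerize C2 (benzylic, α to O1 and to the C3 carbonyl) faster than hydride transfer, and the chiral catalyst should reduce only the 2R ketone from the face anti to the 2-aryl group, so both C2 and C3 of the cis alcohol are set from the racemate.

Step 9
Reactants: 7 1,3-dithiane; 14 4-(benzyloxy)benzaldehyde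
Product: 15 [4-(benzyloxy)phenyl](1,3-dithian-2-yl)methanol (racemic)
Conditions: n-BuLi, THF, −30 °C; then 14, −78 °C; then H2O
Reagents that add atoms: none
Why: Same Corey–Seebach addition as in step 5, the carbinol centre again being left racemic.

Step 10
Reactants: 15 [4-(benzyloxy)phenyl](1,3-dithian-2-yl)methanol; 6 1,5-bis(benzyloxy)-2-(chloromethyl)-3-fluorobenzene
Product: 17 5,7-bis(benzyloxy)-2-[4-(benzyloxy)phenyl]spiro[chromane-3,2'-[1,3]dithiane] (racemic at C2), via lithium alkoxide of the C-benzylated carbinol 16 (not isolated)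
Conditions: n-BuLi (2.0 equiv), THF, −30 °C; then 6, −78 → 0 °C; then DMPU, 65 °C
Reagents that add atoms: none
Why: The same Corey–Seebach alkylation and intramolecular SNAr annulation as in step 6, applied to the 4-benzyloxyphenyl carbinol, with C2 again carried as a racemate.

Step 11
Reactants: 17 the spiro-dithiane flavan of the epiafzelechin series
Product: 18 5,7-bis(benzyloxy)-2-[4-(benzyloxy)phenyl]chroman-3-one (racemic, C2 labile)
Conditions: MeI, CaCO3, MeCN/H2O 9:1, 45 °C
Reagents that add atoms: water O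
Why: Dithioketal hydrolysis by S-methylation as in step 7.

Step 12
Reactants: 18 the flavan-3-one of the epiafzelechin series
Product: 19 (2R,3R)-5,7-bis(benzyloxy)-2-[4-(benzyloxy)phenyl]chroman-3-ol (5,7,4'-tri-O-benzyl-(−)-epiafzelechin)
Conditions: RuCl2[(R)-Xyl-SDP][(S,S)-DPEN] (0.5 mol %), t-BuOK (20 mol %), H2 (50 atm), i-PrOH/toluene, 25 °C
Reagents that add atoms: none
Why: Noyori-type hydrogenation under dynamic kinetic resolution as in step 8, the catalyst setting C3 and the fast base-mediated equilibration supplying the matching 2R ketone, with hydride entering anti to the 2-aryl group to give the cis alcohol.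

Step 13
Reactants: 13 tetra-O-benzylepicatechin
Product: 20 8-bromo-5,7,3',4'-tetra-O-benzylepicatechin (2R,3R)
Conditions: NBS (1.0 equiv), CH2Cl2, −40 → 0 °C
Reagents that add atoms: N-bromosuccinimide O=C1CCC(=O)N1Br
Why: Electrophilic aromatic bromination should go to C8, the most nucleophilic and least hindered position of the phloroglucinol-type ring A, giving the cap that later forces attack at C6.

Step 14
Reactants: 20 8-bromo-tetra-O-benzylepicatechin
Product: 21 8-bromo-5,7,3',4'-tetra-O-benzyl-4β-(2-ethoxyethoxy)epicatechin (2,3-cis, 3,4-trans)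
Conditions: DDQ (2 equiv), 2-ethoxyethanol (5 equiv), CH2Cl2, 25 °C
Reagents that add atoms: 2-ethoxyethanol CCOCCO
Why: Benzylic oxidation: DDQ abstracts hydride from C4, the cation is stabilized by the 5,7-dialkoxy ring A, and the alcohol should add anti to the 3-hydroxyl to set the 4β ether.

Step 15
Reactants: 19 tri-O-benzylepiafzelechin
Product: 22 8-bromo-5,7,4'-tri-O-benzylepiafzelechin (2R,3R)
Conditions: NBS (1.0 equiv), CH2Cl2, −40 → 0 °C
Reagents that add atoms: N-bromosuccinimide O=C1CCC(=O)N1Br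
Why: Electrophilic bromination at C8 as in step 13, the 4-benzyloxyphenyl ring being far less reactive than ring A.

Step 16
Reactants: 22 8-bromo-tri-O-benzylepiafzelechin
Product: 23 8-bromo-5,7,4'-tri-O-benzyl-4β-(2-ethoxyethoxy)epiafzelechin (2,3-cis, 3,4-trans)
Conditions: DDQ (2 equiv), 2-ethoxyethanol (5 equiv), CH2Cl2, 25 °C
Reagents that add atoms: 2-ethoxyethanol CCOCCO
Why: DDQ benzylic oxidation as in step 14, with the alcohol entering trans to the 3-hydroxyl.

Step 17
Reactants: 23 the 4β-(2-ethoxyethoxy) ether of the epiafzelechin series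
Product: 24 8-bromo-5,7,4'-tri-O-benzyl-4β-[(2,6-dimethylphenyl)sulfanyl]epiafzelechin (2,3-cis, 3,4-trans)
Conditions: 2,6-dimethylbenzenethiol (3 equiv), BF3·OEt2 (0.3 equiv), CH2Cl2, −78 → −40 °C
Reagents that add atoms: 2,6-dimethylbenzenethiol Cc1cccc(C)c1S
Why: Lewis-acid exchange through the C4 cation, the thiol attacking trans to the 3-hydroxyl to set the 4β sulfide, a leaving group that a hard Lewis acid does not ionize at low temperature.

Step 18
Reactants: 21 capped 4β-(2-ethoxyethoxy) unit 1; 24 capped 4β-sulfanyl unit 2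
Product: 25 8-bromo-tetra-O-benzylepicatechin-(4β→6)-8-bromo-tri-O-benzyl-4β-[(2,6-dimethylphenyl)sulfanyl]epiafzelechin
Conditions: 24 (3 equiv), BF3·OEt2 (0.5 equiv), CH2Cl2, −78 → −30 °C, slow addition of 21
Reagents that add atoms: none
Why: Friedel–Crafts alkylation in which BF3 ionizes only the C4–O bond of 21 and the cation is attacked by C6 of 24, its only free ring A position because C8 is brominated, anti to the 3-hydroxyl of unit 1 to set the new C4 stereocenter as 4β.

Step 19
Reactants: 13 tetra-O-benzylepicatechin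
Product: 26 5,7,3',4'-tetra-O-benzyl-4β-(2-ethoxyethoxy)epicatechin (2,3-cis, 3,4-trans)
Conditions: DDQ (2 equiv), 2-ethoxyethanol (5 equiv), CH2Cl2, 25 °C
Reagents that add atoms: 2-ethoxyethanol CCOCCO
Why: DDQ benzylic oxidation as in step 14, the alcohol adding trans to the 3-hydroxyl.

Step 20
Reactants: 25 the unit 1–unit 2 sulfide; 26 4β-(2-ethoxyethoxy) unit 3
Product: 27 8-bromo-tetra-O-benzylepicatechin-(4β→6)-8-bromo-tri-O-benzylepiafzelechin-(4β→8)-tetra-O-benzyl-4β-(2-ethoxyethoxy)epicatechin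
Conditions: AgBF4 (1.2 equiv), 2,6-di-tert-butyl-4-methylpyridine (1.5 equiv), 26 (3 equiv), 4 Å molecular sieves, CH2Cl2, −40 → 0 °C
Reagents that add atoms: none
Why: Thiophilic activation in which silver ion removes the C4 sulfide of unit 2 and the cation undergoes Friedel–Crafts attack by C8 of 26, the inherently more nucleophilic ring A position of an uncapped unit, trans to the 3-hydroxyl to give the 4β→8 bond, while the hindered base keeps the medium neutral so that the C4 ether of 26 survives.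

Step 21
Reactants: 27 the unit 1–2–3 trimer; 20 8-bromo-tetra-O-benzylepicatechin
Product: 28 8-bromo-tetra-O-benzylepicatechin-(4β→6)-8-bromo-tri-O-benzylepiafzelechin-(4β→8)-tetra-O-benzylepicatechin-(4β→6)-8-bromo-tetra-O-benzylepicatechin
Conditions: 20 (5 equiv), BF3·OEt2 (0.5 equiv), CH2Cl2, −78 → −30 °C, slow addition of 27
Reagents that add atoms: none
Why: Friedel–Crafts alkylation in which BF3 ionizes the C4 ether of unit 3 and C6 of 20, the only free ring A position of the capped unit, attacks anti to the 3-hydroxyl to give the 4β→6 bond, the excess of 20 and the slow addition suppressing self-coupling of the trimer.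

Step 22
Reactants: 28 the protected tetramer
Product: 29 epicatechin-(4β→6)-epiafzelechin-(4β→8)-epicatechin-(4β→6)-epicatechin (CNP0103636.1)
Conditions: H2 (1 atm), Pd(OH)2/C, Et3N (6 equiv), THF/MeOH/H2O, 25 °C
Reagents that add atoms: none
Why: Catalytic hydrogenolysis should cleave the fifteen benzyl ethers and reduce the three aryl bromides in one operation, with triethylamine buffering the hydrogen bromide so that the acid-labile interflavan bonds and all eleven stereocenters stay untouched.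

**Compound list**

1 | 1,3,5-trifluorobenzene | Fc1cc(F)cc(F)c1 | starting material
2 | benzyl alcohol | OCc1ccccc1 | starting material
3 | 1,3-bis(benzyloxy)-5-fluorobenzene | Fc1cc(OCc2ccccc2)cc(OCc2ccccc2)c1 | intermediate
4 | 2,4-bis(benzyloxy)-6-fluorobenzaldehyde | O=Cc1c(F)cc(OCc2ccccc2)cc1OCc1ccccc1 | intermediate
5 | [2,4-bis(benzyloxy)-6-fluorophenyl]methanol | OCc1c(F)cc(OCc2ccccc2)cc1OCc1ccccc1 | intermediate
6 | 1,5-bis(benzyloxy)-2-(chloromethyl)-3-fluorobenzene | ClCc1c(F)cc(OCc2ccccc2)cc1OCc1ccccc1 | intermediate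
7 | 1,3-dithiane | C1CSCSC1 | starting material
8 | 3,4-bis(benzyloxy)benzaldehyde | O=Cc1ccc(OCc2ccccc2)c(OCc2ccccc2)c1 | starting material
9 | [3,4-bis(benzyloxy)phenyl](1,3-dithian-2-yl)methanol, racemic | OC(c1ccc(OCc2ccccc2)c(OCc2ccccc2)c1)C1SCCCS1 | intermediate
10 | lithium [3,4-bis(benzyloxy)phenyl]{2-[2,4-bis(benzyloxy)-6-fluorobenzyl]-1,3-dithian-2-yl}methanolate, racemic | [Li+].[O-]C(c1ccc(OCc2ccccc2)c(OCc2ccccc2)c1)C1(Cc2c(F)cc(OCc3ccccc3)cc2OCc2ccccc2)SCCCS1 | intermediate
11 | 5,7-bis(benzyloxy)-2-[3,4-bis(benzyloxy)phenyl]spiro[chromane-3,2'-[1,3]dithiane], racemic at C2 | C1CSC2(Cc3c(OCc4ccccc4)cc(OCc4ccccc4)cc3OC2c2ccc(OCc3ccccc3)c(OCc3ccccc3)c2)SC1 | intermediate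
12 | 5,7-bis(benzyloxy)-2-[3,4-bis(benzyloxy)phenyl]chroman-3-one, racemic | O=C1Cc2c(OCc3ccccc3)cc(OCc3ccccc3)cc2OC1c1ccc(OCc2ccccc2)c(OCc2ccccc2)c1 | intermediate
13 | (2R,3R)-5,7-bis(benzyloxy)-2-[3,4-bis(benzyloxy)phenyl]chroman-3-ol (tetra-O-benzylepicatechin) | O[C@@H]1Cc2c(OCc3ccccc3)cc(OCc3ccccc3)cc2O[C@@H]1c1ccc(OCc2ccccc2)c(OCc2ccccc2)c1 | intermediate
14 | 4-(benzyloxy)benzaldehyde | O=Cc1ccc(OCc2ccccc2)cc1 | starting material
15 | [4-(benzyloxy)phenyl](1,3-dithian-2-yl)methanol, racemic | OC(c1ccc(OCc2ccccc2)cc1)C1SCCCS1 | intermediate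
16 | lithium [4-(benzyloxy)phenyl]{2-[2,4-bis(benzyloxy)-6-fluorobenzyl]-1,3-dithian-2-yl}methanolate, racemic | [Li+].[O-]C(c1ccc(OCc2ccccc2)cc1)C1(Cc2c(F)cc(OCc3ccccc3)cc2OCc2ccccc2)SCCCS1 | intermediate
17 | 5,7-bis(benzyloxy)-2-[4-(benzyloxy)phenyl]spiro[chromane-3,2'-[1,3]dithiane], racemic at C2 | C1CSC2(Cc3c(OCc4ccccc4)cc(OCc4ccccc4)cc3OC2c2ccc(OCc3ccccc3)cc2)SC1 | intermediate
18 | 5,7-bis(benzyloxy)-2-[4-(benzyloxy)phenyl]chroman-3-one, racemic | O=C1Cc2c(OCc3ccccc3)cc(OCc3ccccc3)cc2OC1c1ccc(OCc2ccccc2)cc1 | intermediate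
19 | (2R,3R)-5,7-bis(benzyloxy)-2-[4-(benzyloxy)phenyl]chroman-3-ol (tri-O-benzylepiafzelechin) | O[C@@H]1Cc2c(OCc3ccccc3)cc(OCc3ccccc3)cc2O[C@@H]1c1ccc(OCc2ccccc2)cc1 | intermediate
20 | 8-bromo-5,7,3',4'-tetra-O-benzylepicatechin (2R,3R) | O[C@@H]1Cc2c(OCc3ccccc3)cc(OCc3ccccc3)c(Br)c2O[C@@H]1c1ccc(OCc2ccccc2)c(OCc2ccccc2)c1 | intermediate
21 | 8-bromo-5,7,3',4'-tetra-O-benzyl-4β-(2-ethoxyethoxy)epicatechin (2,3-cis, 3,4-trans) | O[C@@H]1[C@@H](OCCOCC)c2c(OCc3ccccc3)cc(OCc3ccccc3)c(Br)c2O[C@@H]1c1ccc(OCc2ccccc2)c(OCc2ccccc2)c1 | intermediate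
22 | 8-bromo-5,7,4'-tri-O-benzylepiafzelechin (2R,3R) | O[C@@H]1Cc2c(OCc3ccccc3)cc(OCc3ccccc3)c(Br)c2O[C@@H]1c1ccc(OCc2ccccc2)cc1 | intermediate
23 | 8-bromo-5,7,4'-tri-O-benzyl-4β-(2-ethoxyethoxy)epiafzelechin (2,3-cis, 3,4-trans) | O[C@@H]1[C@@H](OCCOCC)c2c(OCc3ccccc3)cc(OCc3ccccc3)c(Br)c2O[C@@H]1c1ccc(OCc2ccccc2)cc1 | intermediate
24 | 8-bromo-5,7,4'-tri-O-benzyl-4β-[(2,6-dimethylphenyl)sulfanyl]epiafzelechin (2,3-cis, 3,4-trans) | O[C@@H]1[C@@H](Sc2c(C)cccc2C)c2c(OCc3ccccc3)cc(OCc3ccccc3)c(Br)c2O[C@@H]1c1ccc(OCc2ccccc2)cc1 | intermediate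
25 | 8-bromo-tetra-O-benzylepicatechin-(4β→6)-8-bromo-tri-O-benzyl-4β-[(2,6-dimethylphenyl)sulfanyl]epiafzelechin | O[C@@H]1[C@@H](Sc2c(C)cccc2C)c2c(OCc3ccccc3)c([C@H]3c4c(OCc5ccccc5)cc(OCc5ccccc5)c(Br)c4O[C@H](c4ccc(OCc5ccccc5)c(OCc5ccccc5)c4)[C@@H]3O)c(OCc3ccccc3)c(Br)c2O[C@@H]1c1ccc(OCc2ccccc2)cc1 | intermediate
26 | 5,7,3',4'-tetra-O-benzyl-4β-(2-ethoxyethoxy)epicatechin (2,3-cis, 3,4-trans) | O[C@@H]1[C@@H](OCCOCC)c2c(OCc3ccccc3)cc(OCc3ccccc3)cc2O[C@@H]1c1ccc(OCc2ccccc2)c(OCc2ccccc2)c1 | intermediate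
27 | 8-bromo-tetra-O-benzylepicatechin-(4β→6)-8-bromo-tri-O-benzylepiafzelechin-(4β→8)-tetra-O-benzyl-4β-(2-ethoxyethoxy)epicatechin | O[C@@H]1[C@@H](c2c(OCc3ccccc3)cc(OCc3ccccc3)c3c2O[C@H](c2ccc(OCc4ccccc4)c(OCc4ccccc4)c2)[C@H](O)[C@H]3OCCOCC)c2c(OCc3ccccc3)c([C@H]3c4c(OCc5ccccc5)cc(OCc5ccccc5)c(Br)c4O[C@H](c4ccc(OCc5ccccc5)c(OCc5ccccc5)c4)[C@@H]3O)c(OCc3ccccc3)c(Br)c2O[C@@H]1c1ccc(OCc2ccccc2)cc1 | intermediate
28 | 8-bromo-tetra-O-benzylepicatechin-(4β→6)-8-bromo-tri-O-benzylepiafzelechin-(4β→8)-tetra-O-benzylepicatechin-(4β→6)-8-bromo-tetra-O-benzylepicatechin | O[C@@H]1[C@@H](c2c(OCc3ccccc3)cc(OCc3ccccc3)c3c2O[C@H](c2ccc(OCc4ccccc4)c(OCc4ccccc4)c2)[C@H](O)[C@H]3c2c(OCc4ccccc4)c(Br)c3c(c2OCc2ccccc2)C[C@@H](O)[C@@H](c2ccc(OCc4ccccc4)c(OCc4ccccc4)c2)O3)c2c(OCc3ccccc3)c([C@H]3c4c(OCc5ccccc5)cc(OCc5ccccc5)c(Br)c4O[C@H](c4ccc(OCc5ccccc5)c(OCc5ccccc5)c4)[C@@H]3O)c(OCc3ccccc3)c(Br)c2O[C@@H]1c1ccc(OCc2ccccc2)cc1 | intermediate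
29 | epicatechin-(4β→6)-epiafzelechin-(4β→8)-epicatechin-(4β→6)-epicatechin (CNP0103636.1) | Oc1ccc([C@H]2Oc3cc(O)c([C@H]4c5c(O)cc(O)cc5O[C@H](c5ccc(O)c(O)c5)[C@@H]4O)c(O)c3[C@H](c3c(O)cc(O)c4c3O[C@H](c3ccc(O)c(O)c3)[C@H](O)[C@H]4c3c(O)cc4c(c3O)C[C@@H](O)[C@@H](c3ccc(O)c(O)c3)O4)[C@H]2O)cc1 | target

**Step count and risks**

Total step count: 22. Longest linear sequence: 14 steps (steps 1–4, 10–12, 15–18, 20–22).

Steps most likely to fail:

Step 6. The displacement of fluoride at the only weakly activated C8a may be slow, and meanwhile the hindered alkoxide may fragment by retro-addition into aldehyde and dithianyl anion. The fallback changes the carbon–oxygen bond formation from SNAr to copper catalysis. It sets out from 9 and from commercial 1,3-bis(benzyloxy)-5-bromobenzene F1. Vilsmeier–Haack formylation (POCl3, DMF) should give 2,4-bis(benzyloxy)-6-bromobenzaldehyde F2, NaBH4 the alcohol [2,4-bis(benzyloxy)-6-bromophenyl]methanol F3, and MsCl/Et3N the chloride 1,5-bis(benzyloxy)-3-bromo-2-(chloromethyl)benzene F4. The dianion of 9 (n-BuLi, 2.0 equiv) is alkylated with F4 at −78 °C and quenched cold to the isolated carbinol [3,4-bis(benzyloxy)phenyl]{2-[2,4-bis(benzyloxy)-6-bromobenzyl]-1,3-dithian-2-yl}methanol F5. Ring C is then closed by an Ullmann-type intramolecular etherification (CuI, 1,10-phenanthroline, Cs2CO3, toluene, 110 °C), which comes back to the route at 11.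

Step 20. Silver ion or adventitious acid may ionize the C4 ether of the nucleophile 26 prematurely, so that 26 condenses with itself. The fallback is a convergent union in which the nucleophile carries no leaving group. It sets out from 13 and uses 20 and 25. Iodination of 13 with N-iodosuccinimide should give 8-iodo-tetra-O-benzylepicatechin F7, and DDQ with 2-ethoxyethanol its 4β-(2-ethoxyethoxy) ether F8. Friedel–Crafts coupling of F8 with excess 20 (BF3·OEt2, −78 °C) should give the lower dimer 8-iodo-tetra-O-benzylepicatechin-(4β→6)-8-bromo-tetra-O-benzylepicatechin F9. Iodine–magnesium exchange with i-PrMgCl·LiCl, which leaves the aryl bromide alone, followed by water gives tetra-O-benzylepicatechin-(4β→6)-8-bromo-tetra-O-benzylepicatechin F10. Activation of 25 with AgBF4 and the hindered pyridine in the presence of F10 then comes back to the route at 28.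

Step 8. Epimerization at C2 may be too slow relative to hydride transfer, or facial discrimination by the catalyst may be poor, so that the enantiomeric purity erodes. The fallback replaces catalyst control by substrate control plus resolution. It sets out from 12: LiBH(s-Bu)3 in THF at −78 °C delivers hydride anti to the 2-aryl group and should give the racemic 2,3-cis alcohol, rac-tetra-O-benzylepicatechin F6. Preparative chromatography on a chiral stationary phase then gives the 2R,3R enantiomer, which comes back to the route at 13; the 2S,3S enantiomer is oxidized back to 12 with Dess–Martin periodinane and recycled.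

Further compounds

F1 | step 6 | 1,3-bis(benzyloxy)-5-bromobenzene | Brc1cc(OCc2ccccc2)cc(OCc2ccccc2)c1
F2 | step 6 | 2,4-bis(benzyloxy)-6-bromobenzaldehyde | O=Cc1c(Br)cc(OCc2ccccc2)cc1OCc1ccccc1
F3 | step 6 | [2,4-bis(benzyloxy)-6-bromophenyl]methanol | OCc1c(Br)cc(OCc2ccccc2)cc1OCc1ccccc1
F4 | step 6 | 1,5-bis(benzyloxy)-3-bromo-2-(chloromethyl)benzene | ClCc1c(Br)cc(OCc2ccccc2)cc1OCc1ccccc1
F5 | step 6 | [3,4-bis(benzyloxy)phenyl]{2-[2,4-bis(benzyloxy)-6-bromobenzyl]-1,3-dithian-2-yl}methanol, racemic | OC(c1ccc(OCc2ccccc2)c(OCc2ccccc2)c1)C1(Cc2c(Br)cc(OCc3ccccc3)cc2OCc2ccccc2)SCCCS1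
F6 | step 8 | rac-(2R,3R/2S,3S)-5,7-bis(benzyloxy)-2-[3,4-bis(benzyloxy)phenyl]chroman-3-ol, both cis enantiomers | O[C@@H]1Cc2c(OCc3ccccc3)cc(OCc3ccccc3)cc2O[C@@H]1c1ccc(OCc2ccccc2)c(OCc2ccccc2)c1.O[C@H]1Cc2c(OCc3ccccc3)cc(OCc3ccccc3)cc2O[C@H]1c1ccc(OCc2ccccc2)c(OCc2ccccc2)c1
F7 | step 20 | 8-iodo-5,7,3',4'-tetra-O-benzylepicatechin (2R,3R) | O[C@@H]1Cc2c(OCc3ccccc3)cc(OCc3ccccc3)c(I)c2O[C@@H]1c1ccc(OCc2ccccc2)c(OCc2ccccc2)c1
F8 | step 20 | 8-iodo-5,7,3',4'-tetra-O-benzyl-4β-(2-ethoxyethoxy)epicatechin (2,3-cis, 3,4-trans) | O[C@@H]1[C@@H](OCCOCC)c2c(OCc3ccccc3)cc(OCc3ccccc3)c(I)c2O[C@@H]1c1ccc(OCc2ccccc2)c(OCc2ccccc2)c1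
F9 | step 20 | 8-iodo-tetra-O-benzylepicatechin-(4β→6)-8-bromo-tetra-O-benzylepicatechin | O[C@@H]1[C@@H](c2c(OCc4ccccc4)c(Br)c3c(c2OCc2ccccc2)C[C@@H](O)[C@@H](c2ccc(OCc4ccccc4)c(OCc4ccccc4)c2)O3)c2c(OCc3ccccc3)cc(OCc3ccccc3)c(I)c2O[C@@H]1c1ccc(OCc2ccccc2)c(OCc2ccccc2)c1
F10 | step 20 | tetra-O-benzylepicatechin-(4β→6)-8-bromo-tetra-O-benzylepicatechin | O[C@@H]1[C@@H](c2c(OCc4ccccc4)c(Br)c3c(c2OCc2ccccc2)C[C@@H](O)[C@@H](c2ccc(OCc4ccccc4)c(OCc4ccccc4)c2)O3)c2c(OCc3ccccc3)cc(OCc3ccccc3)cc2O[C@@H]1c1ccc(OCc2ccccc2)c(OCc2ccccc2)c1
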